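## The problem

Compound 22 is 8-(2,4-dihydroxy-6-pentylphenoxy)-6-hydroxy-3-pentylisochromen-1-one. It is an isocoumarin (benzene ring A fused to a pyranone through C4a and C8a) joined by one oxygen at C8 to ring B, a 5-pentylresorcinol bound at C1', the carbon between C2'–OH and the C6' pentyl group.

The diaryl ether is the hard bond. Its ring-B carbon has two ortho substituents, and its ring-A carbon C8 sits next to C8a, which carries the lactone carbonyl C1. Three of the four ortho positions around the oxygen are therefore occupied, and metal-catalysed C–O coupling of the two halves should be slow.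

There is no stereocentre and no alkene geometry to set, so nothing needs to be relayed. Every selectivity question is positional: the pattern on ring A (carbon on C4a, carbonyl on C8a, oxygen on C8 and C6), the 1,2,4,6 pattern on ring B, and 6-endo against 5-exo closure of the lactone.

The sensitive groups are the three free phenols and the enol lactone. Two of the phenols sit on a resorcinol ring that is easily oxidised and easily attacked by electrophiles, and hydroxide or alkoxide opens the lactone to a keto acid. The phenols are therefore carried as methyl ethers to the last step, and the lactone is closed late and under acid.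

The enabling feature is that the ether oxygen (on C8) and the carbonyl carbon (on C8a) occupy neighbouring carbons of ring A. An oxygen nucleophile and a carbon electrophile on adjacent positions are exactly what the two ends of an aryne triple bond take up. C4a, on the other side of C8a, carries the only other carbon substituent, so a chlorine there can first decide which aryne carbon the phenoxide attacks and then be exchanged for the C4–C3–pentyl chain.

## Retrosynthesis

**22 from 21.** The three O–CH3 bonds of the trimethyl ether 21 are cut last. Methyl ethers are preferred to benzyl or silyl groups because they survive hydride base, fluoride, organolithium, palladium and hot trifluoroacetic acid, and because ring B is bought with them in place in 7. The forward step must cleave three aryl methyl ethers without opening the lactone or the diaryl ether.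

**21 from 19.** The pyranone is opened at O2–C3, giving the methyl 2-alkynylbenzoate 19. The neighbouring cut at C3–C4 would need a benzylic anion generated beside an ester on a ring that already carries the crowded ether. The O2–C3 cut only asks the ester carbonyl oxygen to add to an acid-activated alkyne. That closure must be 6-endo. This is expected because it passes through the aromatic 1-methoxyisochromenylium ion 20, whereas 5-exo attack gives no such stabilised cation.

**19 from 17 and 18.** The C4a–C4 bond is cut to the aryl chloride 17 and hept-1-yne 18. The alkyne delivers C4, C3 and the pentyl chain in one purchased piece, so the side chain needs no separate construction. The forward Sonogashira coupling must engage an aryl chloride, which the ortho ester helps and a bulky biarylphosphine allows.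

**17 from 16.** The ester methyl is removed to give acid 16. The ester is needed in the forward direction for two reasons. A free 2-halobenzoic acid gives mixtures of five- and six-membered lactones under palladium. The ester carbonyl is also the nucleophile of the later ring closure.

**16 from 6, 11 and 12 (key disconnection).** Both bonds to ring A at C8 and C8a are cut together: C8–O and C8a–C1. This gives the silyl triflate 6, the phenol 11 and carbon dioxide 12. In the forward step the potassium phenoxide 13, the aryne 14 and the aryl anion 15 are intermediates.

- Cutting only C8–O would require copper-mediated coupling of a 2,6-disubstituted phenol with an ortho-carboxy aryl halide.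
- Cutting O–C1' would require a di-ortho-substituted, electron-rich ring B electrophile, which is worse.
- The aryne route needs no metal. The phenoxide attacks a carbon flanked only by C7–H, and the carboxyl carbon arrives in the same operation.

Two monocyclic benzenes and CO2 replace a tetrasubstituted diaryl ether acid. The forward reaction must meet three demands:

- attack at C8 and not at C8a, which the chlorine secures;
- carboxylation of 15 faster than its protonation or its loss of chloride;
- an electrophile that does not consume the phenoxide. CO2 qualifies because its adduct with a phenoxide forms reversibly, whereas an acyl halide would acylate 13 for good.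

An aryne without the chlorine (a 4-alkoxybenzyne) has little regiochemical bias, which is why the chlorine is kept as a spectator through this step.

**6 from 3, 2 and 1.** The C–Si and O–S bonds of 6 are traced to the silyl ether 3 by bromine–lithium exchange, 1,3-silyl shift from oxygen to carbon (via 4 and 5) and triflation. Compound 3 comes from bromophenol 2, and 2 from 2-chloro-4-methoxyphenol 1 by bromination at the only free position ortho to the hydroxyl. The chlorine is bought in place. The lithium in 4 is meta to it, so no elimination can occur.

**11 from 9 and 7.** The C1'–O bond of phenol 11 is traced to the C1'–CHO bond of aldehyde 9 (aryl migration to oxygen, via formate 10). Aldehyde 9 comes from olivetol dimethyl ether 7 by formylation (via iminium salt 8) at the position para to one methoxy group and ortho to the other. Ring B thus keeps its purchased carbon skeleton and gains only one oxygen.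

## Roads not taken

**Alternative 1: ring B built by Michael–Dieckmann annulation.**
- Cut: ring B is opened at C1'–C6' and C2'–C3'. Ring A, with the ether oxygen already attached, is carried as dimethyl 2-[5-methoxy-2-(methoxycarbonyl)-3-methylphenoxy]propanedioate A1. The other ring-B carbons come from (E)-non-3-en-2-one A2.
- Forward key step: with NaOMe in methanol the anion of A1 adds to A2, and the methyl ketone enolate then closes on a malonate ester. The product is the cyclohexanedione A3, methyl 1-[5-methoxy-2-(methoxycarbonyl)-3-methylphenoxy]-2,4-dioxo-6-pentylcyclohexane-1-carboxylate.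
- Merits: the crowded ether bond is made by simple O-alkylation before it becomes crowded. Only base is needed. The sequence is the classical way to 5-alkylresorcinols.
- Weak points for this target:
  - The Michael donor is a tertiary carbanion that must form a quaternary centre in a reversible addition.
  - A3 must still lose its extra ester and be dehydrogenated to the resorcinol.
  - The new phenols must be protected.
  - The pyranone must then be built from the ring-A methyl group by lateral deprotonation and acylation with strong base beside two esters, followed by cyclisation and deprotection.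
- Comparison: on reliability of the ether bond this road is better than the chosen one, which rests on an untested three-component step. Against that, the chosen plan buys the ring-B pattern ready-made in 7, avoids the aromatisation and the redox adjustment, and reaches the isocoumarin from its key product in mild, well-known steps. Alternative 1 would be the longer route.

**Alternative 2: carboxylate-directed C–H annulation.**
- Cut: the pyranone is removed at C4a–C4 and O2–C3. This leads to 2-(2,4-dimethoxy-6-pentylphenoxy)-4-methoxybenzoic acid A4 and dimethylsulfoxonium 2-oxoheptylide A5.
- Forward key step: with [Cp*RhCl2]2 (trivalent rhodium) and NaOAc, A4 is metalated at its single free ortho C–H. The rhodium carbene from A5 inserts, and the carboxylate oxygen condenses on the ketone. The product is isocoumarin A6, identical with 21 of the chosen route.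
- Merits: no halogen handle, no esterification, and the pyranone is made in one step. After the diaryl ether this road is two steps shorter than the chosen one, a real advantage. Regiochemistry is forced because only one ortho C–H exists.
- Weak points:
  - The road starts from the diaryl ether acid A4 and so leaves the hardest bond unsolved. A4 would have to come from copper coupling of the hindered phenol 11 with a 2-halo-4-methoxybenzoic acid.
  - The chosen aryne step cannot supply A4, because an aryne without the chlorine loses its regiocontrol.
  - The carboxylate is twisted by the ortho aryloxy group, which may slow metalation.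
  - Alkyl acyl sulfoxonium ylides are less well-behaved carbene sources than aroyl ones.
- Comparison: if A4 were easy to make, this would be the better route. The chosen plan sets against it a metal-free ether formation at an unhindered aryne carbon, with the chlorine serving as both regiocontrol and coupling handle.

**Alternative 3: ring B by photochemical Wolff rearrangement and benzannulation.**
- Cut: ring B is opened at C5'–C6', C2'–C3', C4'–C5' and C1'–C2'. This leads to the diazo ketone A7, methyl 2-{[2-(diazoacetyl)hept-1-en-1-yl]oxy}-4-methoxy-6-methylbenzoate, and ethoxyethyne A8.
- Forward key step: irradiation of A7 gives a vinylketene by Wolff shift. It adds A8 in a [2+2] sense, and the cyclobutenone opens and recloses by 6π electrocyclisation. The product is phenol A9, methyl 2-(4-ethoxy-2-hydroxy-6-pentylphenoxy)-4-methoxy-6-methylbenzoate.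
- Merits: the 1,2,4,6 pattern of ring B is set with complete positional control. The two ring-B oxygens emerge differentiated. The ether oxygen is attached to a vinyl carbon before any crowding exists.
- Weak points:
  - A7 is a β-aryloxy enone diazo ketone that itself takes several steps to prepare.
  - The cascade needs photolysis and a volatile ynol ether.
  - The oxygen differentiation is of no use here, since both ring-B oxygens end as free phenols.
  - As in Alternative 1, the pyranone must still be built from the ring-A methyl group with strong base after protecting the new phenol.
- Comparison: this road is the most elegant way to make ring B, and it is better where a differentiated resorcinol is wanted. For this target it rebuilds a ring that can be bought, and it is clearly longer. The chosen plan spends its one ambitious step on the bond that is actually difficult.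

Key step: step 6

## Route

Remark: compound 22 has no stereocentre, so no SMILES below carries a stereodescriptor.
Assumption: 2-chloro-6-fluoro-4-methoxybenzaldehyde F1, needed only in the fallback for step 6, is taken to be a purchasable building block.

Step 1
Reactants: 1 2-chloro-4-methoxyphenol
Product: 2 2-bromo-6-chloro-4-methoxyphenol
Conditions: NBS (1.0 equiv), i-Pr2NH (10 mol %), CH2Cl2, 0 °C
Reagents that add atoms: N-bromosuccinimide, O=C1CCC(=O)N1Br
Why: Amine-catalysed electrophilic ortho-bromination of a phenol; the hydroxyl directs bromine to C6, its only free ortho position, the para position being blocked by methoxy and the positions ortho to methoxy being less activated.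

Step 2
Reactants: 2 2-bromo-6-chloro-4-methoxyphenol
Product: 3 (2-bromo-6-chloro-4-methoxyphenoxy)trimethylsilane
Conditions: HMDS, THF, 70 °C; evaporate
Reagents that add atoms: hexamethyldisilazane, C[Si](C)(C)N[Si](C)(C)C
Why: O-Silylation of a phenol with hexamethyldisilazane; ammonia is the only by-product, so the crude silyl ether can be dried and used directly.

Step 3
Reactants: 3 (2-bromo-6-chloro-4-methoxyphenoxy)trimethylsilane
Product: 6 2-chloro-4-methoxy-6-(trimethylsilyl)phenyl trifluoromethanesulfonate, via aryllithium 4 (not isolated), via lithium silylphenoxide 5 (not isolated)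
Conditions: n-BuLi, THF, −100 → −80 °C; Tf2O, −100 °C → rt
Reagents that add atoms: trifluoromethanesulfonic anhydride, O=S(=O)(OS(=O)(=O)C(F)(F)F)C(F)(F)F
Why: Bromine–lithium exchange gives 4, which undergoes the retro-Brook 1,3-shift of silicon from oxygen to carbon to give 5, and Tf2O sulfonylates the phenoxide; exchange at bromine is far faster than at chlorine, and lithium is meta to chlorine so no elimination can occur.

Step 4
Reactants: 7 1,3-dimethoxy-5-pentylbenzene
Product: 9 2,4-dimethoxy-6-pentylbenzaldehyde, via iminium chloride 8 (not isolated)
Conditions: POCl3, DMF, 0 → 70 °C; aq. NaOAc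
Reagents that add atoms: N,N-dimethylformamide, CN(C)C=O; water, O
Why: Vilsmeier–Haack formylation; the bulky chloroiminium ion attacks the position para to one methoxy and ortho to the other in preference to the more shielded carbon between the two methoxy groups, and iminium salt 8 is hydrolysed on work-up.

Step 5
Reactants: 9 2,4-dimethoxy-6-pentylbenzaldehyde
Product: 11 2,4-dimethoxy-6-pentylphenol, via aryl formate 10 (not isolated)
Conditions: mCPBA, CH2Cl2, 0 °C → rt; then K2CO3, MeOH, rt
Reagents that add atoms: 3-chloroperbenzoic acid, OOC(=O)c1cccc(Cl)c1
Why: Dakin-type oxidation run as a Baeyer–Villiger reaction; the electron-rich aryl group migrates in the Criegee intermediate to give formate 10, which mild methanolysis cleaves to the phenol.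

Step 6
Reactants: 6 2-chloro-4-methoxy-6-(trimethylsilyl)phenyl trifluoromethanesulfonate; 11 2,4-dimethoxy-6-pentylphenol; 12 carbon dioxide
Product: 16 2-chloro-6-(2,4-dimethoxy-6-pentylphenoxy)-4-methoxybenzoic acid, via potassium phenoxide 13 (not isolated), via chloromethoxybenzyne 14 (not isolated), via arylpotassium 15 (not isolated)
Conditions: 11, KH, THF, 0 °C; then 6 (0.8 equiv), KF, 18-crown-6, CO2 (1 atm), THF, 0 °C → rt; aq. HCl
Reagents that add atoms: none
Why: Proposed new method: fluoride attacks silicon in 6 and triflate leaves to give aryne 14; the oxygen of phenoxide 13 adds to the aryne carbon meta to chlorine (C8) to give aryl anion 15 at C8a, and CO2 traps 15 as the carboxylate, which acid work-up converts to 16. The closest known reaction types are the three-component coupling of arynes, amines and CO2 to anthranilic acids and the fluoride-mediated O-arylation of phenols by silyl aryl triflates; what is new is an anionic oxygen nucleophile whose adduct has no internal proton to shift and must be caught by CO2. No ring closes and no stereocentre forms. The required selectivity is regiochemical: the inductively withdrawing chlorine distorts the aryne so that the carbon remote from it is the electrophilic one and the negative charge develops beside the C–Cl bond, and the hindered phenoxide also prefers that carbon on steric grounds because it is flanked only by C7–H. The ortho and para positions of 13 are all substituted, so neither C-arylation nor Kolbe–Schmitt carboxylation can compete, and CO2 binds the phenoxide oxygen only reversibly. The medium is kept free of proton donors (phenoxide pre-formed with KH, THF in place of acetonitrile, KF with 18-crown-6 as the soluble fluoride) so that carboxylation outruns protonation of 15. Saturation with CO2 at 0 °C should likewise outrun loss of chloride from 15, and chlorine is chosen over bromine because it is the slower leaving group in that elimination. The phenoxide is used in slight excess so that carboxylate 16 is not itself arylated by surplus aryne.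

Step 7
Reactants: 16 2-chloro-6-(2,4-dimethoxy-6-pentylphenoxy)-4-methoxybenzoic acid
Product: 17 methyl 2-chloro-6-(2,4-dimethoxy-6-pentylphenoxy)-4-methoxybenzoate
Conditions: MeI, K2CO3, DMF, rt
Reagents that add atoms: iodomethane, CI
Why: SN2 alkylation of the carboxylate, which works where Fischer esterification of a 2,6-disubstituted benzoic acid would fail because no attack at the hindered carbonyl is needed.

Step 8
Reactants: 17 methyl 2-chloro-6-(2,4-dimethoxy-6-pentylphenoxy)-4-methoxybenzoate; 18 hept-1-yne
Product: 19 methyl 2-(2,4-dimethoxy-6-pentylphenoxy)-6-(hept-1-yn-1-yl)-4-methoxybenzoate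
Conditions: PdCl2(MeCN)2 (3 mol %), XPhos (9 mol %), Cs2CO3, MeCN, 85 °C
Reagents that add atoms: none
Why: Copper-free Sonogashira coupling of an aryl chloride; the bulky electron-rich biarylphosphine lets zerovalent palladium insert into the C–Cl bond, which the ortho ester activates, and omitting copper suppresses alkyne homocoupling.

Step 9
Reactants: 19 methyl 2-(2,4-dimethoxy-6-pentylphenoxy)-6-(hept-1-yn-1-yl)-4-methoxybenzoate
Product: 21 8-(2,4-dimethoxy-6-pentylphenoxy)-6-methoxy-3-pentyl-1H-isochromen-1-one, via methoxyisochromenylium trifluoroacetate 20 (not isolated)
Conditions: CF3CO2H (5 equiv), Cu(OTf)2 (5 mol %), ClCH2CH2Cl, 60 °C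
Reagents that add atoms: none
Why: Acid-promoted 6-endo-dig cyclisation of a methyl 2-alkynylbenzoate; the ester carbonyl oxygen adds to the activated alkyne at the pentyl-bearing carbon because this gives the aromatic cation 20, C4 is protonated, and the O-methyl group is transferred to trifluoroacetate.

Step 10
Reactants: 21 8-(2,4-dimethoxy-6-pentylphenoxy)-6-methoxy-3-pentyl-1H-isochromen-1-one
Product: 22 8-(2,4-dihydroxy-6-pentylphenoxy)-6-hydroxy-3-pentyl-1H-isochromen-1-one
Conditions: BBr3 (6 equiv), CH2Cl2, −78 °C → rt; H2O
Reagents that add atoms: none
Why: Lewis-acid cleavage of aryl methyl ethers with BBr3 (bromide attacks the activated methyl groups); the diaryl ether and the isocoumarin lactone are not cleaved under these conditions, and aqueous quench frees the three phenols.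

## Compound list

1 | 2-chloro-4-methoxyphenol | COc1ccc(O)c(Cl)c1 | starting material
2 | 2-bromo-6-chloro-4-methoxyphenol | COc1cc(Cl)c(O)c(Br)c1 | intermediate
3 | (2-bromo-6-chloro-4-methoxyphenoxy)trimethylsilane | COc1cc(Cl)c(O[Si](C)(C)C)c(Br)c1 | intermediate
4 | [3-chloro-5-methoxy-2-(trimethylsilyloxy)phenyl]lithium | COc1cc(Cl)c(O[Si](C)(C)C)c([Li])c1 | intermediate
5 | lithium 2-chloro-4-methoxy-6-(trimethylsilyl)phenoxide | COc1cc(Cl)c([O-])c([Si](C)(C)C)c1.[Li+] | intermediate
6 | 2-chloro-4-methoxy-6-(trimethylsilyl)phenyl trifluoromethanesulfonate | COc1cc(Cl)c(OS(=O)(=O)C(F)(F)F)c([Si](C)(C)C)c1 | intermediate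
7 | 1,3-dimethoxy-5-pentylbenzene (olivetol dimethyl ether) | CCCCCc1cc(OC)cc(OC)c1 | starting material
8 | N-[(2,4-dimethoxy-6-pentylphenyl)methylidene]-N-methylmethanaminium chloride | CCCCCc1cc(OC)cc(OC)c1C=[N+](C)C.[Cl-] | intermediate
9 | 2,4-dimethoxy-6-pentylbenzaldehyde | CCCCCc1cc(OC)cc(OC)c1C=O | intermediate
10 | 2,4-dimethoxy-6-pentylphenyl formate | CCCCCc1cc(OC)cc(OC)c1OC=O | intermediate
11 | 2,4-dimethoxy-6-pentylphenol | CCCCCc1cc(OC)cc(OC)c1O | intermediate
12 | carbon dioxide | O=C=O | starting material
13 | potassium 2,4-dimethoxy-6-pentylphenoxide | CCCCCc1cc(OC)cc(OC)c1[O-].[K+] | intermediate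
14 | 3-chloro-5-methoxybenzyne (1-chloro-5-methoxycyclohexa-1,5-dien-3-yne) | COC1=CC#CC(Cl)=C1 | intermediate
15 | potassium 2-chloro-6-(2,4-dimethoxy-6-pentylphenoxy)-4-methoxybenzen-1-ide | CCCCCc1cc(OC)cc(OC)c1Oc1cc(OC)cc(Cl)[c-]1.[K+] | intermediate
16 | 2-chloro-6-(2,4-dimethoxy-6-pentylphenoxy)-4-methoxybenzoic acid | CCCCCc1cc(OC)cc(OC)c1Oc1cc(OC)cc(Cl)c1C(=O)O | intermediate
17 | methyl 2-chloro-6-(2,4-dimethoxy-6-pentylphenoxy)-4-methoxybenzoate | CCCCCc1cc(OC)cc(OC)c1Oc1cc(OC)cc(Cl)c1C(=O)OC | intermediate
18 | hept-1-yne | CCCCCC#C | starting material
19 | methyl 2-(2,4-dimethoxy-6-pentylphenoxy)-6-(hept-1-yn-1-yl)-4-methoxybenzoate | CCCCCC#Cc1cc(OC)cc(Oc2c(OC)cc(OC)cc2CCCCC)c1C(=O)OC | intermediate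
20 | 8-(2,4-dimethoxy-6-pentylphenoxy)-1,6-dimethoxy-3-pentylisochromenylium trifluoroacetate | CCCCCc1cc2cc(OC)cc(Oc3c(OC)cc(OC)cc3CCCCC)c2c(OC)[o+]1.[O-]C(=O)C(F)(F)F | intermediate
21 | 8-(2,4-dimethoxy-6-pentylphenoxy)-6-methoxy-3-pentyl-1H-isochromen-1-one | CCCCCc1cc2cc(OC)cc(Oc3c(OC)cc(OC)cc3CCCCC)c2c(=O)o1 | intermediate
22 | 8-(2,4-dihydroxy-6-pentylphenoxy)-6-hydroxy-3-pentyl-1H-isochromen-1-one | CCCCCc1cc2cc(O)cc(Oc3c(O)cc(O)cc3CCCCC)c2c(=O)o1 | target

## Step count and risks

Total steps: 10. Longest linear sequence: 8 steps (1, 2, 3, 6, 7, 8, 9, 10, from 2-chloro-4-methoxyphenol 1). The ring-B branch (steps 4 and 5) joins at step 6.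

**Step 6 (key step, proposed new method).**
- Most likely failure: the aryl anion 15 is protonated before it is carboxylated, giving plain O-arylation without the carboxyl group. Any residual phenol or trace water can do this.
- Second risk: 15 loses chloride to form a second aryne, because an aryl anion beside a C–Cl bond is itself an aryne precursor.
- Third risk: the carbonate half-ester of 13 adds through oxygen in place of free phenoxide, which leads to an insertion product with the wrong connectivity.
- Fallback (known chemistry), from phenol 11 back to acid 16: nucleophilic aromatic substitution of 11 (K2CO3, DMF, 100 °C) on 2-chloro-6-fluoro-4-methoxybenzaldehyde F1. The aldehyde activates the ortho fluorine, and fluoride leaves far more readily than chloride. This gives 2-chloro-6-(2,4-dimethoxy-6-pentylphenoxy)-4-methoxybenzaldehyde F2. Pinnick oxidation of F2 (NaClO2, NaH2PO4, 2-methylbut-2-ene, t-BuOH/H2O) then gives 16.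

**Step 8.**
- Most likely failure: slow transfer of the alkyne to the hindered arylpalladium chloride, with oligomerisation of hept-1-yne at the temperature the C–Cl bond requires, so that the alkyne is consumed before coupling.
- Fallback, from ester 17 back to isocoumarin 21 (step 9 is bypassed): the carbon nucleophile is changed from an alkyne to a ketone enolate. Palladium-catalysed α-arylation of heptan-2-one F3 at its methyl group with 17 (Pd(OAc)2, XPhos, K3PO4, toluene, 100 °C) gives methyl 2-(2,4-dimethoxy-6-pentylphenoxy)-4-methoxy-6-(2-oxoheptyl)benzoate F4. Acid-catalysed enol lactonisation of F4 (TsOH, toluene, reflux) closes the pyranone with loss of methanol and gives 21.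

**Step 9.**
- Most likely failure: hydration of the alkyne, or stalling at cation 20 with ring opening on work-up, giving the keto ester in place of the lactone. Electrophilic attack of the activated alkyne on the electron-rich ring B is a further risk.
- Fallback, from 19 back to 21: iodocyclisation of 19 (I2, NaHCO3, CH2Cl2, rt), in which iodide removes the ester methyl group, gives 8-(2,4-dimethoxy-6-pentylphenoxy)-4-iodo-6-methoxy-3-pentyl-1H-isochromen-1-one F5. Palladium-catalysed formate reduction of the C–I bond (Pd(OAc)2, PPh3, HCO2H, Et3N, DMF, 60 °C) then gives 21.

**Step 5.**
- Most likely failure: over-oxidation of the very electron-rich formate or phenol to a quinone by excess peracid, and migration of hydrogen in place of aryl, which would give the benzoic acid.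
- Fallback, from 7 back to 11: bromination of 7 (NBS, MeCN, 0 °C) at the same ring position gives 2-bromo-1,5-dimethoxy-3-pentylbenzene F6. Bromine–lithium exchange and borylation (n-BuLi, THF, −78 °C; B(OMe)3) give dimethyl (2,4-dimethoxy-6-pentylphenyl)boronate F7, which is oxidised without isolation (H2O2, NaOH, 0 °C) to 11.

## Further compounds

F1 | step 6 | 2-chloro-6-fluoro-4-methoxybenzaldehyde | COc1cc(F)c(C=O)c(Cl)c1
F2 | step 6 | 2-chloro-6-(2,4-dimethoxy-6-pentylphenoxy)-4-methoxybenzaldehyde | CCCCCc1cc(OC)cc(OC)c1Oc1cc(OC)cc(Cl)c1C=O
F3 | step 8 | heptan-2-one | CCCCCC(C)=O
F4 | step 8 | methyl 2-(2,4-dimethoxy-6-pentylphenoxy)-4-methoxy-6-(2-oxoheptyl)benzoate | CCCCCC(=O)Cc1cc(OC)cc(Oc2c(OC)cc(OC)cc2CCCCC)c1C(=O)OC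
F5 | step 9 | 8-(2,4-dimethoxy-6-pentylphenoxy)-4-iodo-6-methoxy-3-pentyl-1H-isochromen-1-one | CCCCCc1oc(=O)c2c(Oc3c(OC)cc(OC)cc3CCCCC)cc(OC)cc2c1I
F6 | step 5 | 2-bromo-1,5-dimethoxy-3-pentylbenzene | CCCCCc1cc(OC)cc(OC)c1Br
F7 | step 5 | dimethyl (2,4-dimethoxy-6-pentylphenyl)boronate | CCCCCc1cc(OC)cc(OC)c1B(OC)OC
A1 | alternative 1 | dimethyl 2-[5-methoxy-2-(methoxycarbonyl)-3-methylphenoxy]propanedioate | COC(=O)C(Oc1cc(OC)cc(C)c1C(=O)OC)C(=O)OC
A2 | alternative 1 | (E)-non-3-en-2-one | CCCCC/C=C/C(C)=O
A3 | alternative 1 | methyl 1-[5-methoxy-2-(methoxycarbonyl)-3-methylphenoxy]-2,4-dioxo-6-pentylcyclohexane-1-carboxylate (mixture of stereoisomers) | CCCCCC1CC(=O)CC(=O)C1(Oc1cc(OC)cc(C)c1C(=O)OC)C(=O)OC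
A4 | alternative 2 | 2-(2,4-dimethoxy-6-pentylphenoxy)-4-methoxybenzoic acid | CCCCCc1cc(OC)cc(OC)c1Oc1cc(OC)ccc1C(=O)O
A5 | alternative 2 | dimethylsulfoxonium 2-oxoheptylide | CCCCCC(=O)C=S(C)(C)=O
A6 | alternative 2 | 8-(2,4-dimethoxy-6-pentylphenoxy)-6-methoxy-3-pentyl-1H-isochromen-1-one | CCCCCc1cc2cc(OC)cc(Oc3c(OC)cc(OC)cc3CCCCC)c2c(=O)o1
A7 | alternative 3 | methyl 2-{[2-(diazoacetyl)hept-1-en-1-yl]oxy}-4-methoxy-6-methylbenzoate (alkene geometry not specified) | CCCCCC(=COc1cc(OC)cc(C)c1C(=O)OC)C(=O)C=[N+]=[N-]
A8 | alternative 3 | ethoxyethyne | CCOC#C
A9 | alternative 3 | methyl 2-(4-ethoxy-2-hydroxy-6-pentylphenoxy)-4-methoxy-6-methylbenzoate | CCCCCc1cc(OCC)cc(O)c1Oc1cc(OC)cc(C)c1C(=O)OC
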